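**Plan**

- Cuts (lactone numbering O1, C2 carbonyl, C3, C4, C5): the O-benzyl mask and two helpers (Cl on C3, p-tolylsulfanyl on C5) are put back first. O1–C5 and C3–C4 are then cut in one stroke.
- This leaves a chloro(arylmethyl)ketene that holds the whole vanillyl arm, and an enantiopure (Z)-3-aryl-1-propenyl p-tolyl sulfoxide that holds the trimethoxybenzyl arm.
- Enabling feature: C5 of the butyrolactone ring is an unsubstituted OCH2 beside stereocentre C4. The C4–C5 edge can therefore be an alkene that bears sulfur on C5, and O1–C2(=O)–C3 is a ketene plus the sulfoxide oxygen.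
- Forward: two three-step arms are joined in one flask, which also closes the only non-aromatic ring. Reductive loss of Cl and S, equilibration at C3 and debenzylation follow.
- Stereochemistry: C4 comes from sulfur-to-carbon chirality transfer in a [3,3] shift, with sulfur taken from menthyl p-toluenesulfinate. C3 comes from the thermodynamic trans preference relative to C4.

Key step: step 7

Assumption: the sense of chirality transfer in step 7 is taken from the transition-state model given there. Should experiment show the opposite sense, the commercial enantiomer (1S,2R,5S)-menthyl (R)-p-toluenesulfinate is used in step 2 and nothing else changes.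

**Step 1**
Reactants: 1 3,4,5-trimethoxybenzyl chloride; 2 ethynylmagnesium bromide
Product: 3 1,2,3-trimethoxy-5-(prop-2-yn-1-yl)benzene
Conditions: 2 (1.5 equiv), CuBr (10 mol %), THF, 60 °C
Reagents that add atoms: none
Why: Copper-catalysed cross-coupling of an alkynyl Grignard reagent with an activated benzylic chloride is a standard entry to 3-aryl-1-propynes, and the excess of 2 suppresses double alkylation.

**Step 2**
Reactants: 3 1,2,3-trimethoxy-5-(prop-2-yn-1-yl)benzene; 4 (1R,2S,5R)-menthyl (S)-p-toluenesulfinate
Product: 6 1,2,3-trimethoxy-5-{3-[(S)-(4-methylphenyl)sulfinyl]prop-2-yn-1-yl}benzene, via alkynylmagnesium bromide 5 (not isolated)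
Conditions: EtMgBr (1.05 equiv), THF, 0 °C to rt; then 4, toluene, −20 °C; H2O
Reagents that add atoms: none
Why: Andersen sulfoxide synthesis, in which the alkynyl Grignard reagent 5 displaces menthoxide with clean inversion at sulfur and so sets the sulfur stereocentre (the descriptor reads S only because alkynyl outranks p-tolyl), while the low temperature in toluene holds back propargyl-to-allenyl isomerisation.

**Step 3**
Reactants: 6 alkynyl sulfoxide
Product: 7 1,2,3-trimethoxy-5-{(2Z)-3-[(R)-(4-methylphenyl)sulfinyl]prop-2-en-1-yl}benzene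
Conditions: H2 (1 atm), RhCl(PPh3)3 (5 mol %), toluene, rt
Reagents that add atoms: none
Why: Homogeneous syn hydrogenation of a 1-alkynyl sulfoxide with RhCl(PPh3)3 should stop at the (Z)-alkenyl sulfoxide and leave sulfur untouched (the descriptor changes to R because p-tolyl now outranks alkenyl).

**Step 4**
Reactants: 8 3-(4-hydroxy-3-methoxyphenyl)propanoic acid (dihydroferulic acid)
Product: 9 3-[4-(benzyloxy)-3-methoxyphenyl]propanoic acid
Conditions: BnBr (1.3 equiv), NaOH (2.5 equiv), EtOH/H2O, reflux; then aq. HCl
Reagents that add atoms: benzyl bromide, BrCc1ccccc1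
Why: Williamson ether synthesis on the phenoxide–carboxylate dianion in a protic medium, where the phenoxide is the better nucleophile and any benzyl ester is saponified by the excess hydroxide.

**Step 5**
Reactants: 9 3-[4-(benzyloxy)-3-methoxyphenyl]propanoic acid
Product: 11 racemic 3-[4-(benzyloxy)-3-methoxyphenyl]-2-chloropropanoic acid, via dilithium enediolate 10 (not isolated)
Conditions: LDA (2.2 equiv), THF, −78 to 0 °C; cannulated into CCl4 (3 equiv), THF, −78 °C; aq. HCl
Reagents that add atoms: carbon tetrachloride, ClC(Cl)(Cl)Cl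
Why: Halophilic α-chlorination of a carboxylic acid enediolate with CCl4 is a known route to the α-chloro acids used as chloroketene precursors, inverse addition keeps proton exchange and loss of HCl minor, and the racemic centre is of no consequence because it becomes sp2 in the ketene of step 7.

**Step 6**
Reactants: 11 racemic α-chloro acid
Product: 12 racemic 3-[4-(benzyloxy)-3-methoxyphenyl]-2-chloropropanoyl chloride
Conditions: (COCl)2 (1.5 equiv), DMF (cat.), CH2Cl2, 0 °C to rt; concentrated and used crude
Reagents that add atoms: oxalyl chloride, O=C(Cl)C(=O)Cl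
Why: Standard acid chloride formation through the chloroiminium species from DMF, under conditions that leave the benzyl ether and the secondary chloride intact.

**Step 7**
Reactants: 7 (Z)-alkenyl (R)-sulfoxide; 12 α-chloro acid chloride
Product: 16 (4S)-3-[4-(benzyloxy)-3-methoxybenzyl]-3-chloro-5-[(4-methylphenyl)sulfanyl]-4-(3,4,5-trimethoxybenzyl)dihydrofuran-2(3H)-one (epimer mixture at C3 and C5), via chloroketene 13 (not isolated), via acyloxysulfonium enolate 14 (not isolated), via thionium carboxylate 15 (not isolated)
Conditions: Et3N (2.5 equiv), toluene, 0 °C to rt; 12 (2 equiv) added slowly by syringe pump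
Reagents that add atoms: none
Why: Proposed new method: Et3N dehydrochlorinates 12 to the electrophilic chloroketene 13, the sulfinyl oxygen of 7 adds to the ketene carbonyl carbon to give the vinyl(acyloxy)sulfonium enolate 14, and a charge-accelerated [3,3]-sigmatropic shift over the six atoms C4=C5–S–O–C2=C3 makes C3–C4 and breaks S–O to give the thionium carboxylate 15. The carboxylate oxygen then closes on the thionium carbon C5 in a 5-exo-trig mode (the C=S bond stays outside the new ring), so that O1–C5 and C3–C4 arise in one flask as a formal (3+2) annulation of a C–C(=O)–O unit onto the C4=C5 alkene. The closest known reaction type is the Marino lactonization of enantiopure alkenyl sulfoxides with dichloroketene; new is a ketene with only one chlorine and a full arylmethyl arm, which is less electrophilic but gives a more nucleophilic enolate carbon, and 14 can also be reached by O-acylation of 7 with 12 followed by deprotonation. C4 is controlled by the sulfur stereocentre: A(1,3) strain with the (Z)-substituent holds the sulfur lone pair beside it and p-tolyl pseudo-equatorial in the chair-like array, so the enolate carbon reaches only the alkene face on which the S–O bond lies, and (R)-sulfur with (Z)-geometry maps onto the C4 configuration of the target. C3 (enolate geometry) and C5 (syn addition across the alkene) need no control because step 8 erases both. The step needs the sigmatropic shift to outrun ketene dimerisation, deprotonation at the benzylic CH2 of 14 (vinylogous Pummerer path) and Friedel–Crafts capture of 15 by the electron-rich rings; the intramolecular anionic partners, the slow addition of 12 and the absence of any Lewis acid should secure this.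

**Step 8**
Reactants: 16 chloro sulfanyl lactone
Product: 17 (4R)-3-[4-(benzyloxy)-3-methoxybenzyl]-4-(3,4,5-trimethoxybenzyl)dihydrofuran-2(3H)-one (epimer mixture at C3)
Conditions: Bu3SnH (3 equiv), AIBN (0.2 equiv), toluene, 90 °C
Reagents that add atoms: none
Why: Tin hydride radical chain reduction, in which Bu3Sn radicals abstract the tertiary α-carbonyl chlorine and cleave the C5–S bond of the O,S-acetal (as known for haloketene-derived γ-arylsulfanyl lactones), and the neutral medium excludes loss of HCl towards C4, so that C4 is kept while C3 arises as an epimer mixture.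

**Step 9**
Reactants: 17 lactone, C3 epimer mixture
Product: 18 (3R,4R)-3-[4-(benzyloxy)-3-methoxybenzyl]-4-(3,4,5-trimethoxybenzyl)dihydrofuran-2(3H)-one (trans)
Conditions: DBU (1 equiv), toluene, 100 °C
Reagents that add atoms: none
Why: Thermodynamic epimerisation through the lactone enolate, in which only C3 is acidic and the trans-3,4-dibenzyl arrangement is the more stable one in this lactone class, so that the fixed C4 centre dictates (3R).

**Step 10**
Reactants: 18 trans benzyl ether
Product: 19 (3R,4R)-3-(4-hydroxy-3-methoxybenzyl)-4-(3,4,5-trimethoxybenzyl)dihydrofuran-2(3H)-one (target)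
Conditions: H2 (1 atm), Pd/C (10 wt %), EtOAc/EtOH, rt
Reagents that add atoms: none
Why: Catalytic hydrogenolysis of the aryl benzyl ether under neutral conditions, which touch neither the lactone, the methyl ethers nor the two stereocentres.

**Compound list**

1 | 3,4,5-trimethoxybenzyl chloride | COc1cc(CCl)cc(OC)c1OC | starting material
2 | ethynylmagnesium bromide | C#C[Mg]Br | starting material
3 | 1,2,3-trimethoxy-5-(prop-2-yn-1-yl)benzene | COc1cc(CC#C)cc(OC)c1OC | intermediate
4 | (1R,2S,5R)-menthyl (S)-p-toluenesulfinate | Cc1ccc(cc1)[S@@](=O)O[C@@H]1C[C@H](C)CC[C@H]1C(C)C | starting material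
5 | [3-(3,4,5-trimethoxyphenyl)prop-1-yn-1-yl]magnesium bromide | COc1cc(CC#C[Mg]Br)cc(OC)c1OC | intermediate
6 | 1,2,3-trimethoxy-5-{3-[(S)-(4-methylphenyl)sulfinyl]prop-2-yn-1-yl}benzene | Cc1ccc(cc1)[S@](=O)C#CCc1cc(OC)c(OC)c(OC)c1 | intermediate
7 | 1,2,3-trimethoxy-5-{(2Z)-3-[(R)-(4-methylphenyl)sulfinyl]prop-2-en-1-yl}benzene | Cc1ccc(cc1)[S@](=O)/C=C\Cc1cc(OC)c(OC)c(OC)c1 | intermediate
8 | 3-(4-hydroxy-3-methoxyphenyl)propanoic acid | COc1cc(CCC(=O)O)ccc1O | starting material
9 | 3-[4-(benzyloxy)-3-methoxyphenyl]propanoic acid | COc1cc(CCC(=O)O)ccc1OCc1ccccc1 | intermediate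
10 | dilithium enediolate of 9 | [Li+].[Li+].COc1cc(CC=C([O-])[O-])ccc1OCc1ccccc1 | intermediate
11 | racemic 3-[4-(benzyloxy)-3-methoxyphenyl]-2-chloropropanoic acid | COc1cc(CC(Cl)C(=O)O)ccc1OCc1ccccc1 | intermediate
12 | racemic 3-[4-(benzyloxy)-3-methoxyphenyl]-2-chloropropanoyl chloride | COc1cc(CC(Cl)C(=O)Cl)ccc1OCc1ccccc1 | intermediate
13 | [4-(benzyloxy)-3-methoxybenzyl](chloro)ketene | COc1cc(CC(Cl)=C=O)ccc1OCc1ccccc1 | intermediate
14 | vinyl(acyloxy)sulfonium enolate zwitterion (sulfur configuration as in 7) | COc1cc(CC(Cl)=C([O-])O[S@@+](c2ccc(C)cc2)/C=C\Cc2cc(OC)c(OC)c(OC)c2)ccc1OCc1ccccc1 | intermediate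
15 | thionium carboxylate zwitterion (new C–C bond in place, C–Cl centre unassigned) | COc1cc(CC(Cl)(C([O-])=O)[C@@H](Cc2cc(OC)c(OC)c(OC)c2)C=[S+]c2ccc(C)cc2)ccc1OCc1ccccc1 | intermediate
16 | (4S)-3-[4-(benzyloxy)-3-methoxybenzyl]-3-chloro-5-[(4-methylphenyl)sulfanyl]-4-(3,4,5-trimethoxybenzyl)dihydrofuran-2(3H)-one, epimer mixture at C3 and C5 | COc1cc(CC2(Cl)C(=O)OC(Sc3ccc(C)cc3)[C@@H]2Cc2cc(OC)c(OC)c(OC)c2)ccc1OCc1ccccc1 | intermediate
17 | (4R)-3-[4-(benzyloxy)-3-methoxybenzyl]-4-(3,4,5-trimethoxybenzyl)dihydrofuran-2(3H)-one, epimer mixture at C3 | COc1cc(CC2C(=O)OC[C@@H]2Cc2cc(OC)c(OC)c(OC)c2)ccc1OCc1ccccc1 | intermediate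
18 | (3R,4R)-3-[4-(benzyloxy)-3-methoxybenzyl]-4-(3,4,5-trimethoxybenzyl)dihydrofuran-2(3H)-one | COc1cc(C[C@H]2C(=O)OC[C@@H]2Cc2cc(OC)c(OC)c(OC)c2)ccc1OCc1ccccc1 | intermediate
19 | (3R,4R)-3-(4-hydroxy-3-methoxybenzyl)-4-(3,4,5-trimethoxybenzyl)dihydrofuran-2(3H)-one | COc1cc(C[C@H]2C(=O)OC[C@@H]2Cc2cc(OC)c(OC)c(OC)c2)ccc1O | target

Total step count: 10. Longest linear sequence: 7 (steps 1–3 or 4–6, then 7–10).

**Steps most likely to fail**

Step 7. Three processes could defeat it:
- The mono-chloro ketene may dimerise before the sulfoxide oxygen captures it.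
- The acyloxysulfonium stage may lose a benzylic proton and drift into a vinylogous Pummerer path.
- Chloride may racemise sulfur before the shift takes place.

The fallback sets out from 7 and uses only established chemistry.
- Dichloroketene (Cl3CCOCl, Zn–Cu couple, Et2O) converts 7 by the known lactonization into (4S)-3,3-dichloro-5-[(4-methylphenyl)sulfanyl]-4-(3,4,5-trimethoxybenzyl)dihydrofuran-2(3H)-one F1.
- Bu3SnH/AIBN strips both chlorines and the sulfanyl group to give (R)-4-(3,4,5-trimethoxybenzyl)dihydrofuran-2(3H)-one F2.
- The lithium enolate of F2 (LiHMDS, THF, −78 °C) is alkylated anti to the C4 substituent with 4-(benzyloxy)-3-methoxybenzyl bromide F3, which is made from the commercial benzyl alcohol with PBr3.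
- The sequence comes back at 18, and steps 4–6, 8 and 9 then fall away.

Step 2. The doubly activated propargylic CH2 of the alkynyl sulfoxide may isomerise to the allenyl sulfoxide under the basic magnesium alkoxide conditions. The fallback sets out from 3 and never passes through an alkynyl sulfoxide.
- NIS with AgNO3 (cat.) in acetone gives 5-(3-iodoprop-2-yn-1-yl)-1,2,3-trimethoxybenzene F4.
- Diimide (2-nitrobenzenesulfonohydrazide, Et3N) reduces F4 to 5-[(2Z)-3-iodoprop-2-en-1-yl]-1,2,3-trimethoxybenzene F5.
- Iodine–magnesium exchange with i-PrMgCl·LiCl proceeds with retention to the (Z)-alkenylmagnesium chloride F6.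
- F6 displaces menthoxide from 4 with inversion at sulfur, and the sequence comes back at 7. Step 3 is bypassed as well.

Step 5. Proton exchange between the α-chloro carboxylate and unreacted enediolate may cause over-chlorination and return of acid. Loss of HCl to the cinnamate may also erode the chlorination in the strongly basic medium. The fallback sets out from 9 and replaces halophilic attack by a dianion with electrophilic chlorination of an isolated neutral nucleophile.
- LDA (2.2 equiv) then TMSCl gives the bis(trimethylsilyl) ketene acetal F7, isolated by non-aqueous work-up.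
- NCS in CH2Cl2 (−78 to 0 °C) chlorinates the acetal carbon with no base present.
- Aqueous work-up cleaves the silyl ester, and the sequence comes back at 11.

**Further compounds**

F1 | step 7 | (4S)-3,3-dichloro-5-[(4-methylphenyl)sulfanyl]-4-(3,4,5-trimethoxybenzyl)dihydrofuran-2(3H)-one | O=C1OC(Sc2ccc(C)cc2)[C@H](Cc2cc(OC)c(OC)c(OC)c2)C1(Cl)Cl
F2 | step 7 | (R)-4-(3,4,5-trimethoxybenzyl)dihydrofuran-2(3H)-one | O=C1C[C@@H](Cc2cc(OC)c(OC)c(OC)c2)CO1
F3 | step 7 | 4-(benzyloxy)-3-methoxybenzyl bromide | COc1cc(CBr)ccc1OCc1ccccc1
F4 | step 2 | 5-(3-iodoprop-2-yn-1-yl)-1,2,3-trimethoxybenzene | COc1cc(CC#CI)cc(OC)c1OC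
F5 | step 2 | 5-[(2Z)-3-iodoprop-2-en-1-yl]-1,2,3-trimethoxybenzene | COc1cc(C/C=C\I)cc(OC)c1OC
F6 | step 2 | [(1Z)-3-(3,4,5-trimethoxyphenyl)prop-1-en-1-yl]magnesium chloride | COc1cc(C/C=C\[Mg]Cl)cc(OC)c1OC
F7 | step 5 | bis(trimethylsilyl) ketene acetal of 9 | COc1cc(CC=C(O[Si](C)(C)C)O[Si](C)(C)C)ccc1OCc1ccccc1
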